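## Retrosynthetic overview

1. Last bond made is C6–CH3. A methyl group is delivered axially to the cyclic peroxycarbenium ion of a bicyclic 6-methoxy peroxyketal, and this sets C6.
2. The 1,2-dioxane ring is formed last, from H2O2/MeOH acting on a 1,4-dicarbonyl array (C6 ketone plus the C3 carbonyl of a tetronic acid). The obligatory cis-fusion relays C4 to C3.
3. The lactone ring is formed second, by acetate-enolate Claisen condensation and lactonisation on a lactic-acid dioxolanone. That dioxolanone is the temporary first ring and sets C4 by self-regeneration of stereocentres.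
4. Fragment union at C6–C7 is a Pd-catalysed ketone synthesis from a thioester and an alkylzinc iodide.
5. The side chain is closed at C11–C12 by B-alkyl Suzuki coupling of a chiral-pool pentenyl ether (C8) with an E vinyl iodide made from benzyl bromide and propynyl Grignard.

Assumption: atom labels follow the carbon chain of the target (C1 lactone C=O, C3 hemiketal carbon, C4 lactone C–O carbon, C6 peroxide carbon, C8 side-chain methine, C12=C13 alkene). Commercial Grignard solutions are taken as purchasable. The peroxyketal of step 16 is drawn as its major (axial OMe) anomer, because both anomers give the same cation.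

## Route

Step 1
Reactants: 1 (S)-3-bromo-2-methylpropan-1-ol
Product: 2 (S)-(3-bromo-2-methylpropoxy)(tert-butyl)dimethylsilane
Conditions: TBSCl, imidazole, CH2Cl2, 0 °C to rt
Reagents that add atoms: tert-butyldimethylsilyl chloride, CC(C)(C)[Si](C)(C)Cl
Why: Silyl ether protection masks the OH against the Grignard and borane reagents to come, and the C8 stereocentre comes with the starting material with no bond to it touched.

Step 2
Reactants: 2 (S)-(3-bromo-2-methylpropoxy)(tert-butyl)dimethylsilane, 3 vinylmagnesium bromide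
Product: 4 (R)-tert-butyldimethyl[(2-methylpent-4-en-1-yl)oxy]silane
Conditions: Li2CuCl4 (5 mol %), NMP (4 equiv), THF, 0 °C to rt
Reagents that add atoms: none
Why: Copper-catalysed Kochi-type Grignard cross-coupling replaces the primary bromide by vinyl without touching the neighbouring stereocentre (S becomes R only through CIP priorities).

Step 3
Reactants: 5 benzyl bromide, 6 prop-1-yn-1-ylmagnesium bromide
Product: 7 but-2-yn-1-ylbenzene
Conditions: CuBr·SMe2 (5 mol %), THF, reflux
Reagents that add atoms: none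
Why: Copper(I)-catalysed coupling of an alkynyl Grignard reagent with a reactive benzylic halide gives the skipped aryl alkyne.

Step 4
Reactants: 7 but-2-yn-1-ylbenzene
Product: 9 (E)-(3-iodobut-2-en-1-yl)benzene, via alkenylzirconocene chloride 8 (not isolated)
Conditions: Cp2Zr(H)Cl (1.6 equiv), THF, 40 °C; then I2, 0 °C
Reagents that add atoms: Schwartz reagent, [H][Zr](Cl)(C1C=CC=C1)C1C=CC=C1 (zirconium stays only in 8); iodine, II
Why: In this hydrozirconation–iodinolysis, syn addition of Zr–H places CH3 and CH2Ph cis, excess reagent equilibrates zirconium to the less hindered carbon next to CH3 (about 95:5), and iodinolysis proceeds with retention to the E iodide.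

Step 5
Reactants: 4 (R)-tert-butyldimethyl[(2-methylpent-4-en-1-yl)oxy]silane, 9 (E)-(3-iodobut-2-en-1-yl)benzene
Product: 11 tert-butyl{[(2R,6E)-2,6-dimethyl-8-phenyloct-6-en-1-yl]oxy}dimethylsilane, via B-alkyl-9-BBN adduct 10 (not isolated)
Conditions: 9-BBN-H, THF, rt; then 9, PdCl2(dppf) (5 mol %), AsPh3, Cs2CO3, DMF–H2O, rt
Reagents that add atoms: 9-borabicyclo[3.3.1]nonane, [H]B1C2CCCC1CCC2 (boron stays only in 10)
Why: In this B-alkyl Suzuki–Miyaura coupling, anti-Markovnikov hydroboration of the terminal alkene and Pd-catalysed sp3–sp2 coupling form C11–C12 with retention of the E geometry.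

Step 6
Reactants: 11 tert-butyl{[(2R,6E)-2,6-dimethyl-8-phenyloct-6-en-1-yl]oxy}dimethylsilane
Product: 12 (2R,6E)-2,6-dimethyl-8-phenyloct-6-en-1-ol
Conditions: TBAF, THF, rt
Reagents that add atoms: none
Why: Fluoride-induced desilylation is driven by the strong Si–F bond and leaves the alkene and C8 untouched.

Step 7
Reactants: 12 (2R,6E)-2,6-dimethyl-8-phenyloct-6-en-1-ol
Product: 13 [(2E,7R)-8-iodo-3,7-dimethyloct-2-en-1-yl]benzene
Conditions: I2, PPh3, imidazole, CH2Cl2, 0 °C
Reagents that add atoms: iodine, II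
Why: Appel-type (Garegg–Samuelsson) iodination is an SN2 displacement at the primary carbinol carbon only.

Step 8
Reactants: 14 (S)-lactic acid, 15 pivalaldehyde
Product: 16 (2S,5S)-2-tert-butyl-5-methyl-1,3-dioxolan-4-one
Conditions: TsOH (cat.), pentane, Dean–Stark reflux; crystallisation from pentane at −78 °C
Reagents that add atoms: none
Why: Acid-catalysed acetalisation (first stage of self-regeneration of stereocentres) forms the new acetal centre mainly cis to CH3 (about 4:1), and low-temperature crystallisation gives the pure cis isomer.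

Step 9
Reactants: 16 (2S,5S)-2-tert-butyl-5-methyl-1,3-dioxolan-4-one, 17 allyl bromide
Product: 19 (2S,5R)-5-allyl-2-tert-butyl-5-methyl-1,3-dioxolan-4-one, via lithium enolate 18 (not isolated)
Conditions: LDA, THF, −78 °C; then 17, −78 to −30 °C
Reagents that add atoms: lithium diisopropylamide, [Li+].CC(C)[N-]C(C)C (lithium stays only in 18)
Why: In this Seebach self-regeneration-of-stereocentres alkylation the planar enolate is attacked anti to the tert-butyl group, so allyl takes the place of H with overall retention and sets C4 as R (dr above 95:5).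

Step 10
Reactants: 19 (2S,5R)-5-allyl-2-tert-butyl-5-methyl-1,3-dioxolan-4-one
Product: 20 2-[(2S,4R)-2-tert-butyl-4-methyl-5-oxo-1,3-dioxolan-4-yl]acetaldehyde
Conditions: O3, CH2Cl2, −78 °C; then Me2S, −78 °C to rt
Reagents that add atoms: ozone, [O-][O+]=O
Why: Ozonolysis with reductive work-up cleaves the only alkene and leaves C5–C6 on the quaternary carbon.

Step 11
Reactants: 20 2-[(2S,4R)-2-tert-butyl-4-methyl-5-oxo-1,3-dioxolan-4-yl]acetaldehyde
Product: 21 2-[(2S,4R)-2-tert-butyl-4-methyl-5-oxo-1,3-dioxolan-4-yl]acetic acid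
Conditions: NaClO2, NaH2PO4, 2-methylbut-2-ene, t-BuOH–H2O, rt
Reagents that add atoms: sodium chlorite, [Na+].[O-]Cl=O
Why: Pinnick oxidation converts the aldehyde to the acid at buffered pH, which the acylal tolerates.

Step 12
Reactants: 21 2-[(2S,4R)-2-tert-butyl-4-methyl-5-oxo-1,3-dioxolan-4-yl]acetic acid
Product: 22 S-ethyl 2-[(2S,4R)-2-tert-butyl-4-methyl-5-oxo-1,3-dioxolan-4-yl]ethanethioate
Conditions: EtSH, DCC, DMAP (cat.), CH2Cl2, 0 °C to rt
Reagents that add atoms: ethanethiol, CCS
Why: Steglich-type thioesterification activates C6 for palladium insertion while the ring carbonyl stays inert.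

Step 13
Reactants: 13 [(2E,7R)-8-iodo-3,7-dimethyloct-2-en-1-yl]benzene, 22 S-ethyl 2-[(2S,4R)-2-tert-butyl-4-methyl-5-oxo-1,3-dioxolan-4-yl]ethanethioate
Product: 24 (2S,5R)-2-tert-butyl-5-[(4R,8E)-4,8-dimethyl-2-oxo-10-phenyldec-8-en-1-yl]-5-methyl-1,3-dioxolan-4-one, via alkylzinc iodide 23 (not isolated)
Conditions: Zn dust (BrCH2CH2Br, TMSCl activation), THF, 40 °C; then 22, PdCl2(PPh3)2 (5 mol %), toluene, rt
Reagents that add atoms: zinc, [Zn] (stays only in 23)
Why: The Fukuyama coupling (Pd-catalysed thioester–organozinc ketone synthesis) forms the fragment-joining C6–C7 bond under almost neutral conditions that spare the acylal, the alkene, C4 and C8.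

Step 14
Reactants: 24 (2S,5R)-2-tert-butyl-5-[(4R,8E)-4,8-dimethyl-2-oxo-10-phenyldec-8-en-1-yl]-5-methyl-1,3-dioxolan-4-one
Product: 25 (2S,5R)-2-tert-butyl-5-[(4R,8E)-2,2-dimethoxy-4,8-dimethyl-10-phenyldec-8-en-1-yl]-5-methyl-1,3-dioxolan-4-one
Conditions: HC(OMe)3, TsOH (cat.), MeOH, rt
Reagents that add atoms: trimethyl orthoformate, COC(OC)OC
Why: Acid-catalysed ketalisation with orthoformate as water scavenger masks C6 against aldol addition, Dieckmann closure to a cyclopentanedione and β-elimination in the next step, and the hindered acylal survives at rt.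

Step 15
Reactants: 25 (2S,5R)-2-tert-butyl-5-[(4R,8E)-2,2-dimethoxy-4,8-dimethyl-10-phenyldec-8-en-1-yl]-5-methyl-1,3-dioxolan-4-one, 26 ethyl acetate
Product: 29 (5R)-5-[(4R,8E)-4,8-dimethyl-2-oxo-10-phenyldec-8-en-1-yl]-4-hydroxy-5-methylfuran-2(5H)-one, via lithium enolate of ethyl acetate 27 (not isolated), via open-chain hydroxy keto ester 28 (not isolated)
Conditions: LDA (4.4 equiv), 26 (4.2 equiv), THF, −78 °C; add 25, −78 to −20 °C; then 1 M HCl–THF, rt
Reagents that add atoms: lithium diisopropylamide, [Li+].CC(C)[N-]C(C)C (lithium stays only in 27); water, O (oxygen of the C6 ketone)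
Why: A crossed Claisen condensation on the activated dioxolanone carbonyl expels pivalaldehyde and frees the 4-OH, which lactonises onto the ethyl ester (tetronic acid synthesis) while the acid work-up unmasks the ketone, and no bond to C4 is broken.

Step 16
Reactants: 29 (5R)-5-[(4R,8E)-4,8-dimethyl-2-oxo-10-phenyldec-8-en-1-yl]-4-hydroxy-5-methylfuran-2(5H)-one
Product: 30 (3R,4aR,7aR)-3-[(2R,6E)-2,6-dimethyl-8-phenyloct-6-en-1-yl]-7a-hydroxy-3-methoxy-4a-methyltetrahydro-3H-furo[3,2-c][1,2]dioxin-6(4H)-one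
Conditions: urea·H2O2 (5 equiv), Sc(OTf)3 (10 mol %), MeOH, rt
Reagents that add atoms: hydrogen peroxide (as urea adduct), OO; methanol, CO
Why: Lewis-acid-catalysed peroxyketalisation turns the C6 ketone into the α-methoxy hydroperoxide, which adds to the keto tautomer at C3 (peroxyhemiketalisation), and because only the cis-fused bicycle can close, C4 fixes C3 as R while the alkene is inert.

Step 17
Reactants: 30 (3R,4aR,7aR)-3-[(2R,6E)-2,6-dimethyl-8-phenyloct-6-en-1-yl]-7a-hydroxy-3-methoxy-4a-methyltetrahydro-3H-furo[3,2-c][1,2]dioxin-6(4H)-one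
Product: 33 (3R,4aR,7aR)-3-[(2R,6E)-2,6-dimethyl-8-phenyloct-6-en-1-yl]-7a-hydroxy-3,4a-dimethyltetrahydro-3H-furo[3,2-c][1,2]dioxin-6(4H)-one, via O-trichlorotitanium peroxyketal 31 (not isolated), via O-trichlorotitanium hemiketal 32 (not isolated)
Conditions: Me2Zn (2 equiv) + TiCl4 (4 equiv), CH2Cl2, −78 °C (MeTiCl3, 4 equiv); add 30, −78 to −40 °C; pH 7 phosphate buffer
Reagents that add atoms: dimethylzinc, C[Zn]C (the 6-CH3); titanium tetrachloride, Cl[Ti](Cl)(Cl)Cl (TiCl3 stays only in 31 and 32)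
Why: Proposed new method: SN1-type methyl transfer from MeTiCl3 to a cyclic peroxycarbenium ion, in which the first equivalent caps the 3-OH as a non-basic, electron-poor O–TiCl3 group (CH4 lost), a second equivalent abstracts the more Lewis-basic exocyclic 6-OMe (C3 cannot ionise because it is flanked by the acyloxy carbon C4 and by CH2C=O), and the resulting C6=O(+)–O half-chair, with the lactone oxygen on C4 and the C3–O[Ti] group pseudo-axial and 4-CH3 and C2 pseudo-equatorial, is methylated along the axial trajectory on the face cis to the lactone oxygen, so that C6 is set as R with the side chain equatorial; d0 Ti(IV) cannot reduce the O–O bond, the only C3 bond antiperiplanar to O–O is the poorly migrating C3–CH2C(=O) bond so Criegee-type cleavage is slow, and MeTiCl3 ignores lactones and scavenges any HCl that could add to the alkene; the closest known reaction types are the TiCl4- or SnCl4-mediated substitution of peroxyketals by allylsilanes and silyl enol ethers via peroxycarbenium ions and the MeTiCl3 (Me2Zn/TiCl4) methylation of ketals and tertiary chlorides, but a methyl-metal reagent has not been coupled with a peroxycarbenium ion.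

## Compound list

1 | (S)-3-bromo-2-methylpropan-1-ol | BrC[C@@H](C)CO | starting material
2 | (S)-(3-bromo-2-methylpropoxy)(tert-butyl)dimethylsilane | BrC[C@@H](C)CO[Si](C)(C)C(C)(C)C | intermediate
3 | vinylmagnesium bromide | C=C[Mg]Br | starting material
4 | (R)-tert-butyldimethyl[(2-methylpent-4-en-1-yl)oxy]silane | C=CC[C@@H](C)CO[Si](C)(C)C(C)(C)C | intermediate
5 | benzyl bromide | BrCc1ccccc1 | starting material
6 | prop-1-yn-1-ylmagnesium bromide | CC#C[Mg]Br | starting material
7 | but-2-yn-1-ylbenzene | CC#CCc1ccccc1 | intermediate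
8 | chlorobis(cyclopentadienyl)[(E)-4-phenylbut-2-en-2-yl]zirconium | C/C(=C\Cc1ccccc1)[Zr](Cl)(C1C=CC=C1)C1C=CC=C1 | intermediate
9 | (E)-(3-iodobut-2-en-1-yl)benzene | C/C(I)=C\Cc1ccccc1 | intermediate
10 | 9-[(4R)-5-(tert-butyldimethylsilyloxy)-4-methylpentyl]-9-borabicyclo[3.3.1]nonane | B1(CCC[C@@H](C)CO[Si](C)(C)C(C)(C)C)C2CCCC1CCC2 | intermediate
11 | tert-butyl{[(2R,6E)-2,6-dimethyl-8-phenyloct-6-en-1-yl]oxy}dimethylsilane | C/C(=C\Cc1ccccc1)CCC[C@@H](C)CO[Si](C)(C)C(C)(C)C | intermediate
12 | (2R,6E)-2,6-dimethyl-8-phenyloct-6-en-1-ol | C/C(=C\Cc1ccccc1)CCC[C@@H](C)CO | intermediate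
13 | [(2E,7R)-8-iodo-3,7-dimethyloct-2-en-1-yl]benzene | C/C(=C\Cc1ccccc1)CCC[C@@H](C)CI | intermediate
14 | (S)-lactic acid | C[C@H](O)C(=O)O | starting material
15 | pivalaldehyde | CC(C)(C)C=O | starting material
16 | (2S,5S)-2-tert-butyl-5-methyl-1,3-dioxolan-4-one | C[C@@H]1O[C@H](C(C)(C)C)OC1=O | intermediate
17 | allyl bromide | C=CCBr | starting material
18 | lithium (2S)-2-tert-butyl-5-methyl-1,3-dioxol-4-olate | CC1=C([O-])O[C@@H](C(C)(C)C)O1.[Li+] | intermediate
19 | (2S,5R)-5-allyl-2-tert-butyl-5-methyl-1,3-dioxolan-4-one | C=CC[C@@]1(C)O[C@H](C(C)(C)C)OC1=O | intermediate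
20 | 2-[(2S,4R)-2-tert-butyl-4-methyl-5-oxo-1,3-dioxolan-4-yl]acetaldehyde | O=CC[C@@]1(C)O[C@H](C(C)(C)C)OC1=O | intermediate
21 | 2-[(2S,4R)-2-tert-butyl-4-methyl-5-oxo-1,3-dioxolan-4-yl]acetic acid | OC(=O)C[C@@]1(C)O[C@H](C(C)(C)C)OC1=O | intermediate
22 | S-ethyl 2-[(2S,4R)-2-tert-butyl-4-methyl-5-oxo-1,3-dioxolan-4-yl]ethanethioate | CCSC(=O)C[C@@]1(C)O[C@H](C(C)(C)C)OC1=O | intermediate
23 | [(2R,6E)-2,6-dimethyl-8-phenyloct-6-en-1-yl]zinc iodide | C/C(=C\Cc1ccccc1)CCC[C@@H](C)C[Zn]I | intermediate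
24 | (2S,5R)-2-tert-butyl-5-[(4R,8E)-4,8-dimethyl-2-oxo-10-phenyldec-8-en-1-yl]-5-methyl-1,3-dioxolan-4-one | C/C(=C\Cc1ccccc1)CCC[C@@H](C)CC(=O)C[C@@]1(C)O[C@H](C(C)(C)C)OC1=O | intermediate
25 | (2S,5R)-2-tert-butyl-5-[(4R,8E)-2,2-dimethoxy-4,8-dimethyl-10-phenyldec-8-en-1-yl]-5-methyl-1,3-dioxolan-4-one | C/C(=C\Cc1ccccc1)CCC[C@@H](C)CC(OC)(OC)C[C@@]1(C)O[C@H](C(C)(C)C)OC1=O | intermediate
26 | ethyl acetate | CCOC(C)=O | starting material
27 | lithium 1-ethoxyethen-1-olate | C=C([O-])OCC.[Li+] | intermediate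
28 | ethyl (4R,8R,12E)-4-hydroxy-6,6-dimethoxy-4,8,12-trimethyl-3-oxo-14-phenyltetradec-12-enoate | C/C(=C\Cc1ccccc1)CCC[C@@H](C)CC(OC)(OC)C[C@@](C)(O)C(=O)CC(=O)OCC | intermediate
29 | (5R)-5-[(4R,8E)-4,8-dimethyl-2-oxo-10-phenyldec-8-en-1-yl]-4-hydroxy-5-methylfuran-2(5H)-one | C/C(=C\Cc1ccccc1)CCC[C@@H](C)CC(=O)C[C@@]1(C)OC(=O)C=C1O | intermediate
30 | (3R,4aR,7aR)-3-[(2R,6E)-2,6-dimethyl-8-phenyloct-6-en-1-yl]-7a-hydroxy-3-methoxy-4a-methyltetrahydro-3H-furo[3,2-c][1,2]dioxin-6(4H)-one (major anomer) | C/C(=C\Cc1ccccc1)CCC[C@@H](C)C[C@]1(OC)C[C@@]2(C)OC(=O)C[C@@]2(O)OO1 | intermediate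
31 | 7a-O-trichlorotitanium derivative of 30 | C/C(=C\Cc1ccccc1)CCC[C@@H](C)C[C@]1(OC)C[C@@]2(C)OC(=O)C[C@@]2(O[Ti](Cl)(Cl)Cl)OO1 | intermediate
32 | 7a-O-trichlorotitanium derivative of 33 | C/C(=C\Cc1ccccc1)CCC[C@@H](C)C[C@]1(C)C[C@@]2(C)OC(=O)C[C@@]2(O[Ti](Cl)(Cl)Cl)OO1 | intermediate
33 | (3R,4aR,7aR)-3-[(2R,6E)-2,6-dimethyl-8-phenyloct-6-en-1-yl]-7a-hydroxy-3,4a-dimethyltetrahydro-3H-furo[3,2-c][1,2]dioxin-6(4H)-one (CNP0361739.2) | C/C(=C\Cc1ccccc1)CCC[C@@H](C)C[C@]1(C)C[C@@]2(C)OC(=O)C[C@@]2(O)OO1 | target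

## Totals

Total step count: 17.
Longest linear sequence: 10 steps (1, 2, 5, 6, 7, 13, 14, 15, 16, 17). The branches 3, 4, 5… and 8–12, 13… are equally long, so the ratio is 10/17 = 0.59.

## Steps most likely to fail

**Step 17 (new methylation).**
- Risks: loss of the ring peroxide oxygen instead of OMe, Hock/Criegee fragmentation of the cation, or attack of the methyl-metal on O–O.
- The fallback uses known chemistry, sets out from 24 and returns to the route at 33.
- Non-basic Takai–Lombardo methylenation (Zn, CH2Br2, TiCl4) of the ketone gives the methylidene dioxolanone F1.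
- The Claisen/lactonisation conditions of step 15 give the methylidene tetronic acid F2.
- Cobalt-catalysed Mukaiyama–Isayama hydroperoxysilylation (Co(thd)2, O2, Et3SiH, DCE) is stopped at partial conversion so that the faster 1,1-disubstituted alkene reacts first. It gives the tertiary triethylsilyl peroxide F3 as both C6 epimers.
- HF·pyridine frees the hydroperoxide, which closes onto C3 to give 33 together with the 6-epimeric peroxyhemiketal F4. The two are separated by HPLC.

**Step 16 (peroxyketalisation and ring closure).**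
- Risks: the tetronic acid is strongly enolised and the α-methoxy hydroperoxide is a weak nucleophile, so the bicycle may not close and gem-dihydroperoxides may build up.
- The fallback reverses the order of ring formation, sets out from 25 and returns at 30.
- 25 is condensed with the lithium enolate of tert-butyl acetate and quenched cold with NH4Cl. This gives the open-chain tert-butyl hydroxy keto ester F7, which does not lactonise and has a true ketone at C3.
- Anhydrous ethereal H2O2 with catalytic camphorsulfonic acid exchanges one ketal methoxy group for OOH. The hydroperoxide then closes onto C3 to give the monocyclic 1,2-dioxan-3-ol F8.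
- Brief treatment with TFA in CH2Cl2 closes the lactone from the 4-OH onto the tert-butyl ester and gives 30.

**Step 15 (intermolecular Claisen on a hindered carbonyl).**
- Risks: slow attack next to the quaternary carbon, self-condensation of the enolate, and consumption of the enolate by the released aldehyde.
- The fallback makes the C2–C3 bond intramolecularly, sets out from 25 and returns at 29.
- Catalytic NaOMe in MeOH opens the acylal to the methyl hydroxy ester F5.
- Ac2O, Et3N and DMAP (40 °C) give the tertiary acetate F6.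
- LiHMDS (2.5 equiv, THF, −78 °C to rt) closes the acetate enolate onto the methyl ester (Dieckmann-type tetronic acid synthesis). Work-up with 1 M HCl cleaves the ketal and gives 29.

## Further compounds

F1 | step 17 | (2S,5R)-2-tert-butyl-5-[(4R,8E)-4,8-dimethyl-2-methylidene-10-phenyldec-8-en-1-yl]-5-methyl-1,3-dioxolan-4-one | C/C(=C\Cc1ccccc1)CCC[C@@H](C)CC(=C)C[C@@]1(C)O[C@H](C(C)(C)C)OC1=O
F2 | step 17 | (5R)-5-[(4R,8E)-4,8-dimethyl-2-methylidene-10-phenyldec-8-en-1-yl]-4-hydroxy-5-methylfuran-2(5H)-one | C/C(=C\Cc1ccccc1)CCC[C@@H](C)CC(=C)C[C@@]1(C)OC(=O)C=C1O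
F3 | step 17 | (5R)-4-hydroxy-5-methyl-5-[(4R,8E)-2,4,8-trimethyl-10-phenyl-2-(triethylsilylperoxy)dec-8-en-1-yl]furan-2(5H)-one (both C6 epimers) | C/C(=C\Cc1ccccc1)CCC[C@@H](C)CC(C)(OO[Si](CC)(CC)CC)C[C@@]1(C)OC(=O)C=C1O
F4 | step 17 | (3S,4aR,7aR)-3-[(2R,6E)-2,6-dimethyl-8-phenyloct-6-en-1-yl]-7a-hydroxy-3,4a-dimethyltetrahydro-3H-furo[3,2-c][1,2]dioxin-6(4H)-one | C/C(=C\Cc1ccccc1)CCC[C@@H](C)C[C@@]1(C)C[C@@]2(C)OC(=O)C[C@@]2(O)OO1
F5 | step 15 | methyl (2R,6R,10E)-2-hydroxy-4,4-dimethoxy-2,6,10-trimethyl-12-phenyldodec-10-enoate | C/C(=C\Cc1ccccc1)CCC[C@@H](C)CC(OC)(OC)C[C@@](C)(O)C(=O)OC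
F6 | step 15 | methyl (2R,6R,10E)-2-acetoxy-4,4-dimethoxy-2,6,10-trimethyl-12-phenyldodec-10-enoate | C/C(=C\Cc1ccccc1)CCC[C@@H](C)CC(OC)(OC)C[C@@](C)(OC(C)=O)C(=O)OC
F7 | step 16 | tert-butyl (4R,8R,12E)-4-hydroxy-6,6-dimethoxy-4,8,12-trimethyl-3-oxo-14-phenyltetradec-12-enoate | C/C(=C\Cc1ccccc1)CCC[C@@H](C)CC(OC)(OC)C[C@@](C)(O)C(=O)CC(=O)OC(C)(C)C
F8 | step 16 | tert-butyl 2-{(4R)-6-[(2R,6E)-2,6-dimethyl-8-phenyloct-6-en-1-yl]-3,4-dihydroxy-6-methoxy-4-methyl-1,2-dioxan-3-yl}acetate | C/C(=C\Cc1ccccc1)CCC[C@@H](C)CC1(OC)C[C@@](C)(O)C(O)(CC(=O)OC(C)(C)C)OO1
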